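The cyclohexane ring (C6 = CH bearing the acyloxypropyl chain, C7 = enal-bearing carbon, C8, C9, C10 = carbinol, C11 = quaternary) is split into a 1,4-dicarbonyl (C7–C10, 4-oxopentanal) and a vicinal bis-nucleophile (C6–C11). The key step exploits the 1,4-relationship of C7 and C10 and the two-carbon branch C12–C13 on C11: a 1,2-bis(boronate), made by enantioselective diboration of a (Z)-3-methyl-1,3-diene, undergoes tandem double allylboration, forging C6–C7 at the aldehyde and then C10–C11 at the ketone, and sets C6, C10 and C11 at once. The C11 vinyl group left behind takes the side chain by B-alkyl Suzuki coupling; C7 oxidation, isopropenyl addition and oxidative transposition give the Z-enal.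

Key step: step 7

Remark on labels: C1 = CHO, C2 = its α-carbon, C3 = OCH2 of the acyloxypropyl chain, C4, C5, ring C6–C11 as above, C12 and C13 = the two CH2 groups on C11, C14=C15, C16 = CH–OAc.

Assumption: the (S,S)-phosphonite in step 5 is taken to give the 6S boronate 7; if the sense of induction on this diene is the opposite, the (R,R)-ligand is used instead.

Step 1
Reactants: 1 butane-1,4-diol; 2 decanoyl chloride
Product: 3 4-hydroxybutyl decanoate
Conditions: 1 (5 equiv), Et3N, CH2Cl2, 0 °C
Reagents that add atoms: none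
Why: Nucleophilic acyl substitution on a symmetrical diol used in excess should stop at the mono-ester, the surplus diol being washed out with water.

Step 2
Reactants: 3 4-hydroxybutyl decanoate
Product: 4 4-oxobutyl decanoate
Conditions: Dess–Martin periodinane, CH2Cl2, rt
Reagents that add atoms: none
Why: Dess–Martin oxidation should take the primary alcohol to the aldehyde without touching the ester.

Step 3
Reactants: 4 4-oxobutyl decanoate
Product: 5 (4Z)-5-iodohex-4-en-1-yl decanoate
Conditions: EtPPh3I, n-BuLi, THF, 0 °C; I2, −78 °C; NaN(SiMe3)2, −20 °C; then 4, −78 °C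
Reagents that add atoms: ethyltriphenylphosphonium iodide CC[P+](c1ccccc1)(c1ccccc1)c1ccccc1.[I-]; iodine II
Why: Stork–Zhao olefination with the non-stabilised α-iodo ylide should give the Z-iodoalkene (iodine cis to the chain) under kinetic control, the ester being inert to the ylide at low temperature.

Step 4
Reactants: 5 (4Z)-5-iodohex-4-en-1-yl decanoate
Product: 6 (4Z)-5-methylhepta-4,6-dien-1-yl decanoate
Conditions: tributyl(vinyl)stannane, Pd2(dba)3, AsPh3, NMP, rt
Reagents that add atoms: tributyl(vinyl)stannane C=C[Sn](CCCC)(CCCC)CCCC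
Why: Stille coupling at zerovalent palladium should proceed with retention of the alkene geometry, so that the vinyl group ends cis to the chain (Z-diene).

Step 5
Reactants: 6 (4Z)-5-methylhepta-4,6-dien-1-yl decanoate
Product: 7 (4Z,6S)-5-methyl-6,7-bis(4,4,5,5-tetramethyl-1,3,2-dioxaborolan-2-yl)hept-4-en-1-yl decanoate
Conditions: B2(pin)2, Pt(dba)3 (3 mol%), (S,S)-3,5-diisopropylphenyl-TADDOL phenylphosphonite (6 mol%), THF, 60 °C
Reagents that add atoms: bis(pinacolato)diboron CC1(C)OB(OC1(C)C)B1OC(C)(C)C(C)(C)O1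
Why: Platinum-catalysed enantioselective 1,2-diboration should add across the terminal alkene only, because the cis-substituted diene cannot reach the s-cis geometry needed for 1,4-addition, and the chiral phosphonite sets the boron-bearing stereocentre C12 (6S in 7).

Step 6
Reactants: 8 5-hydroxypentan-2-one
Product: 9 4-oxopentanal
Conditions: Dess–Martin periodinane, CH2Cl2, rt (solution used directly)
Reagents that add atoms: none
Why: Dess–Martin oxidation should convert the primary alcohol to the aldehyde and leave the methyl ketone unchanged.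

Step 7
Reactants: 7 (4Z,6S)-5-methyl-6,7-bis(4,4,5,5-tetramethyl-1,3,2-dioxaborolan-2-yl)hept-4-en-1-yl decanoate; 9 4-oxopentanal
Product: 12 3-[(1S,2S,3S,6S)-2-ethenyl-3,6-dihydroxy-2,3-dimethylcyclohexyl]propyl decanoate, via E-allylboronate keto borate 10 (not isolated), via cyclised bis-borate 11 (not isolated)
Conditions: 9 (1.1 equiv, added over 6 h), CH2Cl2, rt; then toluene, 60 °C; then H2O/MeOH, rt
Reagents that add atoms: none
Why: The secondary allylic boronate of 7 adds to the aldehyde of 9 through a closed six-membered (boron–oxygen bonded) transition state at C6, which moves the double bond to C11=C12 and turns the primary C13–B bond into a new γ,γ-disubstituted E-allylboronate (10) that then adds through C11 to the tethered methyl ketone C10 in a second closed transition state. The closest known reaction type is the tandem double allylboration of 1,4-dicarbonyl compounds by diene-derived 1,2-bis(boronates), used here in the sense in which the ketone step builds the quaternary carbon. The carbocycle is closed by this second, intramolecular allylboration as a 6-exo-trig attack of the alkene terminus C11 on the ketone carbon (C=O and C11=C12 both exocyclic), through a trans-fused pair of chairs (boron chair and forming ring). C6 is set by the boron-bearing stereocentre C12 of 7 (the Z-substituent on C6 must sit axial, which forces the CH2B group equatorial, fixes the reacting face and gives the E geometry of 10), C7 by the equatorial aldehyde chain (it is erased later), and C11 and C10 by C6 through the second chair, in which the C6 chain and the C7 oxygen are equatorial and the C11 methyl and the ketone methyl axial, so that the C10 hydroxyl ends cis to the C11 methyl and to the C6 chain. The step needs aldehyde-before-ketone chemoselectivity (intrinsic reactivity, slow addition of 9), γ-selectivity (closed transition states) and the E-allylboronate (secured by the Z-diene, since an E-diene would pass through the Z-allylboronate to the C10 epimer). Mild hydrolysis of the two B–O bonds then frees diol 12.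

Step 8
Reactants: 13 prop-2-yn-1-ol
Product: 15 (2E)-3-iodo-2-methylprop-2-en-1-ol, via alkenylalane 14 (not isolated)
Conditions: AlMe3 (3 equiv), Cp2ZrCl2 (0.25 equiv), CH2Cl2, 0 °C to rt; then I2, THF, −30 °C
Reagents that add atoms: trimethylaluminium C[Al](C)C; iodine II
Why: Negishi zirconium-catalysed carboalumination adds methyl and aluminium syn across the alkyne with methyl on the internal carbon, and iodinolysis with retention should give the E-iodoalkene.

Step 9
Reactants: 15 (2E)-3-iodo-2-methylprop-2-en-1-ol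
Product: 16 (2E)-3-iodo-2-methylprop-2-enal
Conditions: MnO2, CH2Cl2, rt
Reagents that add atoms: none
Why: Allylic oxidation with MnO2 should give the enal without loss of the alkene geometry.

Step 10
Reactants: 16 (2E)-3-iodo-2-methylprop-2-enal; 17 geranyl chloride
Product: 19 rac-(1E,5E)-1-iodo-2,6,10-trimethylundeca-1,5,9-trien-3-ol, via geranylbarium chloride 18 (not isolated)
Conditions: BaI2, lithium biphenylide, THF, rt; 17 (slight excess), −78 °C; then 16, −78 °C
Reagents that add atoms: none
Why: Allylbarium reagents (Barbier-type addition) react with aldehydes through their less substituted α-carbon with retention of the E geometry, which should give the linear homoallylic alcohol as a racemate without touching the vinyl iodide at −78 °C.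

Step 11
Reactants: 19 rac-(1E,5E)-1-iodo-2,6,10-trimethylundeca-1,5,9-trien-3-ol
Product: 20 (1E,5E)-1-iodo-2,6,10-trimethylundeca-1,5,9-trien-3-one
Conditions: Dess–Martin periodinane, NaHCO3, CH2Cl2, 0 °C
Reagents that add atoms: none
Why: Buffered Dess–Martin oxidation should give the enone while the 5,6-double bond stays out of conjugation.

Step 12
Reactants: 20 (1E,5E)-1-iodo-2,6,10-trimethylundeca-1,5,9-trien-3-one
Product: 21 (1E,3R,5E)-1-iodo-2,6,10-trimethylundeca-1,5,9-trien-3-ol
Conditions: (S)-2-methyl-CBS-oxazaborolidine (20 mol%), catecholborane, toluene, −78 °C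
Reagents that add atoms: none
Why: Corey–Bakshi–Shibata reduction, in which the α-methylalkenyl group acts as the large substituent and the CH2 group as the small one, should deliver hydride 1,2 to give the 3R alcohol (C16) with the (S)-catalyst.

Step 13
Reactants: 21 (1E,3R,5E)-1-iodo-2,6,10-trimethylundeca-1,5,9-trien-3-ol
Product: 22 (1E,3R,5E)-1-iodo-2,6,10-trimethylundeca-1,5,9-trien-3-yl acetate
Conditions: Ac2O, pyridine, DMAP (cat.), CH2Cl2, 0 °C
Reagents that add atoms: acetic anhydride CC(=O)OC(C)=O
Why: DMAP-catalysed acyl transfer should acetylate the secondary alcohol with retention at C16.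

Step 14
Reactants: 12 3-[(1S,2S,3S,6S)-2-ethenyl-3,6-dihydroxy-2,3-dimethylcyclohexyl]propyl decanoate; 22 (1E,3R,5E)-1-iodo-2,6,10-trimethylundeca-1,5,9-trien-3-yl acetate
Product: 24 3-[(1S,2S,3S,6S)-2-[(3E,5R,7E)-5-acetoxy-4,8,12-trimethyltrideca-3,7,11-trien-1-yl]-3,6-dihydroxy-2,3-dimethylcyclohexyl]propyl decanoate, via B-alkyl-9-BBN 23 (not isolated)
Conditions: 9-BBN dimer (3.5 equiv, allowing for the two hydroxyls), THF, 0 to 45 °C; then aq. Cs2CO3, 22, Pd(dppf)Cl2 (5 mol%), AsPh3, DMF, rt
Reagents that add atoms: none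
Why: 9-BBN should hydroborate only the monosubstituted vinyl group (anti-Markovnikov), and the B-alkyl borane should then undergo Suzuki–Miyaura coupling with the vinyl iodide with retention of its E geometry, the mild base at room temperature leaving both esters intact.

Step 15
Reactants: 24 3-[(1S,2S,3S,6S)-2-[(3E,5R,7E)-5-acetoxy-4,8,12-trimethyltrideca-3,7,11-trien-1-yl]-3,6-dihydroxy-2,3-dimethylcyclohexyl]propyl decanoate
Product: 25 3-[(1S,2S,3S)-2-[(3E,5R,7E)-5-acetoxy-4,8,12-trimethyltrideca-3,7,11-trien-1-yl]-3-hydroxy-2,3-dimethyl-6-oxocyclohexyl]propyl decanoate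
Conditions: Dess–Martin periodinane, NaHCO3, CH2Cl2, 0 °C to rt
Reagents that add atoms: none
Why: Dess–Martin oxidation should convert the only secondary alcohol (C7) to the ketone under non-epimerising conditions, the tertiary C10 alcohol being inert.

Step 16
Reactants: 25 3-[(1S,2S,3S)-2-[(3E,5R,7E)-5-acetoxy-4,8,12-trimethyltrideca-3,7,11-trien-1-yl]-3-hydroxy-2,3-dimethyl-6-oxocyclohexyl]propyl decanoate
Product: 26 3-[(1S,2S,3S)-2-[(3E,5R,7E)-5-acetoxy-4,8,12-trimethyltrideca-3,7,11-trien-1-yl]-3,6-dihydroxy-2,3-dimethyl-6-(prop-1-en-2-yl)cyclohexyl]propyl decanoate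
Conditions: isopropenylmagnesium bromide (2.5 equiv), LaCl3·2LiCl (1 equiv), THF, −40 °C; then aq. NH4Cl
Reagents that add atoms: isopropenylmagnesium bromide CC(=C)[Mg]Br
Why: LaCl3·2LiCl-promoted Grignard 1,2-addition should be faster at the ketone than at either ester and suppresses enolisation, so that C6 is not epimerised, while the configuration of the new carbinol carbon C7 is immaterial because it becomes sp2 in step 17.

Step 17
Reactants: 26 3-[(1S,2S,3S)-2-[(3E,5R,7E)-5-acetoxy-4,8,12-trimethyltrideca-3,7,11-trien-1-yl]-3,6-dihydroxy-2,3-dimethyl-6-(prop-1-en-2-yl)cyclohexyl]propyl decanoate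
Product: 27 3-[(1R,2S,3S,6Z)-2-[(3E,5R,7E)-5-acetoxy-4,8,12-trimethyltrideca-3,7,11-trien-1-yl]-3-hydroxy-2,3-dimethyl-6-(1-oxopropan-2-ylidene)cyclohexyl]propyl decanoate (CNP0199124.2)
Conditions: pyridinium chlorochromate C5H5NH[CrO3Cl], 4 Å molecular sieves, CH2Cl2, rt
Reagents that add atoms: none
Why: In this Babler–Dauben oxidative transposition the tertiary chromate ester undergoes a [3,3]-shift to the primary allylic chromate, which is oxidised to the enal, and the Z geometry (formyl group cis to C6) should prevail because the more substituted ring neighbour C6 avoids the C2 methyl group both in the chair transition state and in the product (allylic strain).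

Compound list
1 | butane-1,4-diol | OCCCCO | starting material
2 | decanoyl chloride | CCCCCCCCCC(=O)Cl | starting material
3 | 4-hydroxybutyl decanoate | CCCCCCCCCC(=O)OCCCCO | intermediate
4 | 4-oxobutyl decanoate | CCCCCCCCCC(=O)OCCCC=O | intermediate
5 | (4Z)-5-iodohex-4-en-1-yl decanoate | CCCCCCCCCC(=O)OCCC/C=C(C)\I | intermediate
6 | (4Z)-5-methylhepta-4,6-dien-1-yl decanoate | CCCCCCCCCC(=O)OCCC/C=C(C)\C=C | intermediate
7 | (4Z,6S)-5-methyl-6,7-bis(4,4,5,5-tetramethyl-1,3,2-dioxaborolan-2-yl)hept-4-en-1-yl decanoate | CCCCCCCCCC(=O)OCCC/C=C(C)\[C@@H](B1OC(C)(C)C(C)(C)O1)CB1OC(C)(C)C(C)(C)O1 | intermediate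
8 | 5-hydroxypentan-2-one | CC(=O)CCCO | starting material
9 | 4-oxopentanal | CC(=O)CCC=O | intermediate
10 | (4S,5S)-8-oxo-5-[(4,4,5,5-tetramethyl-1,3,2-dioxaborolan-2-yl)oxy]-4-[(2E)-4-(4,4,5,5-tetramethyl-1,3,2-dioxaborolan-2-yl)but-2-en-2-yl]nonyl decanoate (E-allylboronate keto borate) | CCCCCCCCCC(=O)OCCC[C@@H](/C(C)=C/CB1OC(C)(C)C(C)(C)O1)[C@@H](OB1OC(C)(C)C(C)(C)O1)CCC(C)=O | intermediate (not isolated)
11 | 3-[(1S,2S,3S,6S)-2-ethenyl-2,3-dimethyl-3,6-bis[(4,4,5,5-tetramethyl-1,3,2-dioxaborolan-2-yl)oxy]cyclohexyl]propyl decanoate (cyclised bis-borate) | CCCCCCCCCC(=O)OCCC[C@@H]1[C@@H](OB2OC(C)(C)C(C)(C)O2)CC[C@](C)(OB2OC(C)(C)C(C)(C)O2)[C@@]1(C)C=C | intermediate (not isolated)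
12 | 3-[(1S,2S,3S,6S)-2-ethenyl-3,6-dihydroxy-2,3-dimethylcyclohexyl]propyl decanoate | CCCCCCCCCC(=O)OCCC[C@@H]1[C@@H](O)CC[C@](C)(O)[C@@]1(C)C=C | intermediate
13 | prop-2-yn-1-ol | C#CCO | starting material
14 | dimethyl[(1E)-3-[(dimethylalumanyl)oxy]-2-methylprop-1-en-1-yl]alumane (alkenylalane) | C[Al](C)/C=C(\C)CO[Al](C)C | intermediate (not isolated)
15 | (2E)-3-iodo-2-methylprop-2-en-1-ol | I/C=C(\C)CO | intermediate
16 | (2E)-3-iodo-2-methylprop-2-enal | I/C=C(\C)C=O | intermediate
17 | geranyl chloride, (2E)-1-chloro-3,7-dimethylocta-2,6-diene | ClC/C=C(\C)CCC=C(C)C | starting material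
18 | geranylbarium chloride | Cl[Ba]C/C=C(\C)CCC=C(C)C | intermediate (not isolated)
19 | rac-(1E,5E)-1-iodo-2,6,10-trimethylundeca-1,5,9-trien-3-ol | I/C=C(\C)C(O)C/C=C(\C)CCC=C(C)C | intermediate
20 | (1E,5E)-1-iodo-2,6,10-trimethylundeca-1,5,9-trien-3-one | I/C=C(\C)C(=O)C/C=C(\C)CCC=C(C)C | intermediate
21 | (1E,3R,5E)-1-iodo-2,6,10-trimethylundeca-1,5,9-trien-3-ol | I/C=C(\C)[C@@H](C/C=C(\C)CCC=C(C)C)O | intermediate
22 | (1E,3R,5E)-1-iodo-2,6,10-trimethylundeca-1,5,9-trien-3-yl acetate | I/C=C(\C)[C@@H](C/C=C(\C)CCC=C(C)C)OC(C)=O | intermediate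
23 | 3-[(1S,2S,3S,6S)-2-[2-(9-borabicyclo[3.3.1]nonan-9-yl)ethyl]-3,6-dihydroxy-2,3-dimethylcyclohexyl]propyl decanoate (B-alkyl-9-BBN) | CCCCCCCCCC(=O)OCCC[C@@H]1[C@@H](O)CC[C@](C)(O)[C@@]1(C)CCB1C2CCCC1CCC2 | intermediate (not isolated)
24 | 3-[(1S,2S,3S,6S)-2-[(3E,5R,7E)-5-acetoxy-4,8,12-trimethyltrideca-3,7,11-trien-1-yl]-3,6-dihydroxy-2,3-dimethylcyclohexyl]propyl decanoate | CCCCCCCCCC(=O)OCCC[C@@H]1[C@@H](O)CC[C@](C)(O)[C@@]1(C)CC/C=C(\C)[C@@H](C/C=C(\C)CCC=C(C)C)OC(C)=O | intermediate
25 | 3-[(1S,2S,3S)-2-[(3E,5R,7E)-5-acetoxy-4,8,12-trimethyltrideca-3,7,11-trien-1-yl]-3-hydroxy-2,3-dimethyl-6-oxocyclohexyl]propyl decanoate | CCCCCCCCCC(=O)OCCC[C@@H]1C(=O)CC[C@](C)(O)[C@@]1(C)CC/C=C(\C)[C@@H](C/C=C(\C)CCC=C(C)C)OC(C)=O | intermediate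
26 | 3-[(1S,2S,3S)-2-[(3E,5R,7E)-5-acetoxy-4,8,12-trimethyltrideca-3,7,11-trien-1-yl]-3,6-dihydroxy-2,3-dimethyl-6-(prop-1-en-2-yl)cyclohexyl]propyl decanoate (either epimer at the new carbinol carbon) | CCCCCCCCCC(=O)OCCC[C@@H]1C(O)(C(C)=C)CC[C@](C)(O)[C@@]1(C)CC/C=C(\C)[C@@H](C/C=C(\C)CCC=C(C)C)OC(C)=O | intermediate
27 | 3-[(1R,2S,3S,6Z)-2-[(3E,5R,7E)-5-acetoxy-4,8,12-trimethyltrideca-3,7,11-trien-1-yl]-3-hydroxy-2,3-dimethyl-6-(1-oxopropan-2-ylidene)cyclohexyl]propyl decanoate (CNP0199124.2) | CCCCCCCCCC(=O)OCCC[C@@H]1/C(=C(/C)C=O)CC[C@](C)(O)[C@@]1(C)CC/C=C(\C)[C@@H](C/C=C(\C)CCC=C(C)C)OC(C)=O | target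

Total step count: 17.
Longest linear sequence: 10 steps (steps 1–5, 7, 14–17 from butane-1,4-diol; the branch from prop-2-yn-1-ol, steps 8–13 and 14–17, is equally long).

Steps most likely to fail

Step 7. The intramolecular ketone allylation at the hindered γ,γ-disubstituted terminus may be too slow, so that 10 is consumed by a second molecule of aldehyde, or the ring may close through the other chair and give the C10 epimer. The fallback sets out from 7 and 9 and returns at 12. Only the first allylation is run at room temperature, and the remaining allylic C–B bond is oxidised (NaBO3·4H2O, THF/H2O) to the keto diol (4S,5S)-5-hydroxy-4-[(2E)-4-hydroxybut-2-en-2-yl]-8-oxononyl decanoate F1. Corey–Kim bromination (N-bromosuccinimide, Me2S, CH2Cl2, −20 °C) of the primary allylic alcohol should give (4S,5S)-4-[(2E)-4-bromobut-2-en-2-yl]-5-hydroxy-8-oxononyl decanoate F2. An indium-mediated intramolecular Barbier allylation (In powder, THF/H2O, rt), which also reacts through the γ-carbon C11 in a cyclic transition state, should then close the ring to 12.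

Step 16. The Grignard reagent may attack the acetate or the decanoate in competition with the hindered ketone, or the ketone may be enolised. The fallback sets out from 25 and returns at 26. The addition is run with excess reagent and the crude product is treated with K2CO3 in MeOH to remove both acyl groups on purpose, giving the tetraol 3-[(1S,2S,3S)-3,6-dihydroxy-2-[(3E,5R,7E)-5-hydroxy-4,8,12-trimethyltrideca-3,7,11-trien-1-yl]-2,3-dimethyl-6-(prop-1-en-2-yl)cyclohexyl]propan-1-ol F3. Decanoyl chloride (1 equiv) with 2,4,6-collidine in CH2Cl2 at −78 °C should acylate only the primary hydroxyl to give the mono-decanoate F4. Ac2O/pyridine/DMAP at 0 °C then acetylates the single secondary hydroxyl, the two tertiary ones being unreactive, to return 26.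

Step 14. Hydroboration of the vinyl group on the quaternary carbon may be slow, 9-BBN may be consumed by the free hydroxyls, or the allylic acetate may be ionised by zerovalent palladium. The fallback sets out from 12 and returns at 24. Hydroboration with the smaller BH3·SMe2 (THF, 0 °C) and NaBO3·4H2O oxidation should give 3-[(1S,2S,3S,6S)-3,6-dihydroxy-2-(2-hydroxyethyl)-2,3-dimethylcyclohexyl]propyl decanoate F5. An Appel reaction (I2, PPh3, imidazole, CH2Cl2, 0 °C) should convert only the primary alcohol to the iodide 3-[(1S,2S,3S,6S)-3,6-dihydroxy-2-(2-iodoethyl)-2,3-dimethylcyclohexyl]propyl decanoate F6. A nickel-catalysed reductive cross-electrophile coupling of F6 with 22 (NiCl2(dme), 4,4′-di-tert-butyl-2,2′-bipyridine, Zn, DMA, rt) should then join C13 to C14 with retention of the vinyl geometry to give 24.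

Further compounds
F1 | step 7 | (4S,5S)-5-hydroxy-4-[(2E)-4-hydroxybut-2-en-2-yl]-8-oxononyl decanoate | CCCCCCCCCC(=O)OCCC[C@@H](/C(C)=C/CO)[C@@H](O)CCC(C)=O
F2 | step 7 | (4S,5S)-4-[(2E)-4-bromobut-2-en-2-yl]-5-hydroxy-8-oxononyl decanoate | CCCCCCCCCC(=O)OCCC[C@@H](/C(C)=C/CBr)[C@@H](O)CCC(C)=O
F3 | step 16 | 3-[(1S,2S,3S)-3,6-dihydroxy-2-[(3E,5R,7E)-5-hydroxy-4,8,12-trimethyltrideca-3,7,11-trien-1-yl]-2,3-dimethyl-6-(prop-1-en-2-yl)cyclohexyl]propan-1-ol | OCCC[C@@H]1C(O)(C(C)=C)CC[C@](C)(O)[C@@]1(C)CC/C=C(\C)[C@@H](C/C=C(\C)CCC=C(C)C)O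
F4 | step 16 | 3-[(1S,2S,3S)-3,6-dihydroxy-2-[(3E,5R,7E)-5-hydroxy-4,8,12-trimethyltrideca-3,7,11-trien-1-yl]-2,3-dimethyl-6-(prop-1-en-2-yl)cyclohexyl]propyl decanoate | CCCCCCCCCC(=O)OCCC[C@@H]1C(O)(C(C)=C)CC[C@](C)(O)[C@@]1(C)CC/C=C(\C)[C@@H](C/C=C(\C)CCC=C(C)C)O
F5 | step 14 | 3-[(1S,2S,3S,6S)-3,6-dihydroxy-2-(2-hydroxyethyl)-2,3-dimethylcyclohexyl]propyl decanoate | CCCCCCCCCC(=O)OCCC[C@@H]1[C@@H](O)CC[C@](C)(O)[C@@]1(C)CCO
F6 | step 14 | 3-[(1S,2S,3S,6S)-3,6-dihydroxy-2-(2-iodoethyl)-2,3-dimethylcyclohexyl]propyl decanoate | CCCCCCCCCC(=O)OCCC[C@@H]1[C@@H](O)CC[C@](C)(O)[C@@]1(C)CCI
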